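**Retrosynthetic overview**
1. Target 15 ⇐ dibenzoate 14 (O-debenzylation) ⇐ diol 13 (benzoylation) ⇐ dimethyl (2R,3R)-2,3-dibenzylsuccinate 12 (ester reduction).
2. The plan rests on C9 and C9', the two benzoyloxymethyl carbons. Each is a carboxyl-level one-carbon unit on one of the adjacent stereocentres C8 and C8' of the open C7–C8–C8'–C7' chain between ring B (3-hydroxy-4-methoxyphenyl) and ring A (4-hydroxy-3-methoxyphenyl). Cutting C8–C9 and C8'–C9' in 12 leaves the flat E-alkene 11, to which two CO2Me groups are added syn under a chiral palladium catalyst.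
3. 11 ⇐ Julia–Kocienski olefination at C8=C8' of arylacetaldehyde 3 (ring A, two carbons) with the 2-arylethyl phenyltetrazolyl sulfone 10 (ring B, two carbons). The sulfonyl-bearing carbon becomes C8, so the tether must be two carbons long; a 3-arylpropyl sulfone would give a 1,5-diarylpent-2-ene instead.
4. 3 comes from O-benzylvanillin 1 by one-carbon homologation; 10 comes from O-benzylisovanillin 4 by methylenation, hydroboration, Mitsunobu thioetherification and oxidation.
5. No ring is formed in the route; all four benzene rings are bought intact.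

Key step: step 8

Assumption: lignan numbering is used (C7/C7' benzylic CH2, C8/C8' stereocentres, C9/C9' CH2O carbons; ring B on C7, ring A on C7'), and the target is (8R,8'R).
Assumption: which antipode of the chiral ligand in step 8 leads to the (R,R)-diester cannot be predicted with confidence; the choice would be fixed in a first screen (both are accessible from tert-leucinol).

**Route**

Step 1
Reactants: 1 4-(benzyloxy)-3-methoxybenzaldehyde
Product: 2 1-(benzyloxy)-2-methoxy-4-(2-methoxyethenyl)benzene (E/Z mixture)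
Conditions: (methoxymethyl)triphenylphosphonium chloride, KOtBu, THF, 0 °C → rt
Reagents that add atoms: (methoxymethyl)triphenylphosphonium chloride, COC[P+](c1ccccc1)(c1ccccc1)c1ccccc1.[Cl-]
Why: Wittig olefination of a non-enolisable aryl aldehyde with the methoxymethylene ylide should give the enol ether, whose E/Z ratio is irrelevant because both isomers hydrolyse to the same aldehyde.

Step 2
Reactants: 2 1-(benzyloxy)-2-methoxy-4-(2-methoxyethenyl)benzene
Product: 3 2-[4-(benzyloxy)-3-methoxyphenyl]acetaldehyde
Conditions: 2 M aq. HCl, THF, 40 °C; short silica plug, used at once in step 7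
Reagents that add atoms: water, O
Why: Acid-catalysed enol ether hydrolysis (protonation at the benzylic carbon, water capture of the oxocarbenium ion, loss of methanol) should unmask the arylacetaldehyde, while the aryl benzyl and methyl ethers are stable to dilute acid.

Step 3
Reactants: 4 3-(benzyloxy)-4-methoxybenzaldehyde
Product: 5 2-(benzyloxy)-4-ethenyl-1-methoxybenzene
Conditions: methyltriphenylphosphonium bromide, KOtBu, THF, 0 °C → rt
Reagents that add atoms: methyltriphenylphosphonium bromide, C[P+](c1ccccc1)(c1ccccc1)c1ccccc1.[Br-]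
Why: Wittig methylenation of the aryl aldehyde should give the styrene without touching the benzyl ether.

Step 4
Reactants: 5 2-(benzyloxy)-4-ethenyl-1-methoxybenzene
Product: 7 2-[3-(benzyloxy)-4-methoxyphenyl]ethanol, via B-alkyl-9-BBN adduct 6 (not isolated)
Conditions: 9-BBN (0.5 M in THF), 0 °C → rt; then 3 M aq. NaOH, 30% H2O2, 0 °C → rt
Reagents that add atoms: 9-borabicyclo[3.3.1]nonane, B1C2CCCC1CCC2 (boron unit of intermediate 6); hydrogen peroxide, OO (oxygen of 7)
Why: Anti-Markovnikov hydroboration with the bulky dialkylborane puts boron on the terminal carbon of the styrene, and alkaline peroxide oxidation of the C–B bond should give the primary 2-arylethanol.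

Step 5
Reactants: 7 2-[3-(benzyloxy)-4-methoxyphenyl]ethanol; 8 1-phenyl-1H-tetrazole-5-thiol
Product: 9 5-({2-[3-(benzyloxy)-4-methoxyphenyl]ethyl}sulfanyl)-1-phenyl-1H-tetrazole
Conditions: PPh3, DIAD, THF, 0 °C → rt
Reagents that add atoms: none
Why: Mitsunobu thioetherification, in which the acidic heteroaryl thiol displaces the alkoxyphosphonium derivative of the unhindered primary alcohol by SN2, should give the sulfide.

Step 6
Reactants: 9 5-({2-[3-(benzyloxy)-4-methoxyphenyl]ethyl}sulfanyl)-1-phenyl-1H-tetrazole
Product: 10 5-({2-[3-(benzyloxy)-4-methoxyphenyl]ethyl}sulfonyl)-1-phenyl-1H-tetrazole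
Conditions: (NH4)6Mo7O24·4H2O (10 mol %), 30% aq. H2O2, EtOH, 0 °C → rt
Reagents that add atoms: hydrogen peroxide, OO
Why: Molybdate-catalysed peroxide oxidation takes the sulfide through the sulfoxide to the sulfone and should leave the benzyl ether and the electron-rich arene untouched.

Step 7
Reactants: 10 5-({2-[3-(benzyloxy)-4-methoxyphenyl]ethyl}sulfonyl)-1-phenyl-1H-tetrazole; 3 2-[4-(benzyloxy)-3-methoxyphenyl]acetaldehyde
Product: 11 (E)-1-[3-(benzyloxy)-4-methoxyphenyl]-4-[4-(benzyloxy)-3-methoxyphenyl]but-2-ene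
Conditions: 10, KN(SiMe3)2 (1.1 equiv), DME, −60 °C, 30 min; then 3 in DME, −60 °C → rt
Reagents that add atoms: none
Why: Julia–Kocienski olefination, in which the pre-metalated phenyltetrazolyl sulfone adds to the aldehyde at low temperature faster than it deprotonates it, and Smiles rearrangement with anti-elimination of SO2 and tetrazololate from the anti adduct favoured by potassium in DME, should give the E-alkene with C8=C8' in the middle of a four-carbon chain.

Step 8
Reactants: 11 (E)-1-[3-(benzyloxy)-4-methoxyphenyl]-4-[4-(benzyloxy)-3-methoxyphenyl]but-2-ene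
Product: 12 dimethyl (2R,3R)-2-[3-(benzyloxy)-4-methoxybenzyl]-3-[4-(benzyloxy)-3-methoxybenzyl]succinate
Conditions: Pd(OCOCF3)2 (5 mol %), 4,4'-di-tert-butyl-2,2'-bi(2-oxazoline) (6 mol %, the enantiomer that delivers the (R,R)-diester), p-TsOH·H2O (5 mol %), 1,4-benzoquinone (1.5 equiv), CO (10 bar), MeOH/THF 7:1, 20 °C
Reagents that add atoms: carbon monoxide, [C-]#[O+]; methanol, CO
Why: Proposed new method: a ligated methoxycarbonyl–palladium species (from divalent palladium, CO and methanol) should add syn across C8=C8' by migratory insertion, the new alkyl–palladium bond should insert CO faster than it loses a beta-hydride under CO pressure, and methanolysis of the acyl–palladium releases the succinate while benzoquinone returns zerovalent palladium to the divalent state. The closest known reaction type is the syn-stereospecific oxidative bis-alkoxycarbonylation of 1,2-disubstituted alkenes with Pd(OCOCF3)2 and aryl alpha-diimine ligands, together with the ligand-controlled asymmetric bis-alkoxycarbonylation of styrenes; what is new is enantiocontrol on an unactivated internal alkene, for which a chiral alpha-diimine (the bioxazoline) is chosen so that the electronic character of the proven ligands is kept. No ring is closed. The relative configuration of C8 and C8' follows from syn addition of two identical groups to the E-alkene, which can only give the (R*,R*) diester, and the absolute configuration is set by the C2-symmetric ligand, whose tert-butyl groups flank the coordination site and should make one alkene face bind and insert preferentially. Because both alkene carbons receive a CO2Me group and the alkene is nearly C2-symmetric, the regiochemistry of the first insertion has no consequence, so the step needs only face selectivity and chemoselectivity against alkene migration and allylic C–H activation. The substrate has no directing group, but the ester carbonyl installed in the first insertion can chelate palladium in a five-membered ring and thereby hold the alkyl intermediate against beta-hydride loss toward the benzylic C7/C7' positions.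

Step 9
Reactants: 12 dimethyl (2R,3R)-2-[3-(benzyloxy)-4-methoxybenzyl]-3-[4-(benzyloxy)-3-methoxybenzyl]succinate
Product: 13 (2R,3R)-2-[3-(benzyloxy)-4-methoxybenzyl]-3-[4-(benzyloxy)-3-methoxybenzyl]butane-1,4-diol
Conditions: LiAlH4, THF, 0 °C → rt; Fieser work-up
Reagents that add atoms: none
Why: Hydride reduction of both methyl esters to primary alcohols is faster than enolisation, so C8 and C8' should keep their configuration.

Step 10
Reactants: 13 (2R,3R)-2-[3-(benzyloxy)-4-methoxybenzyl]-3-[4-(benzyloxy)-3-methoxybenzyl]butane-1,4-diol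
Product: 14 (2R,3R)-2-[3-(benzyloxy)-4-methoxybenzyl]-3-[4-(benzyloxy)-3-methoxybenzyl]butane-1,4-diyl dibenzoate
Conditions: BzCl (2.5 equiv), pyridine, DMAP (cat.), CH2Cl2, 0 °C → rt
Reagents that add atoms: benzoyl chloride, O=C(Cl)c1ccccc1
Why: DMAP-catalysed acylation of the two primary alcohols with benzoyl chloride should give the dibenzoate while the phenols remain masked as benzyl ethers.

Step 11
Reactants: 14 (2R,3R)-2-[3-(benzyloxy)-4-methoxybenzyl]-3-[4-(benzyloxy)-3-methoxybenzyl]butane-1,4-diyl dibenzoate
Product: 15 (2R,3R)-2-(3-hydroxy-4-methoxybenzyl)-3-(4-hydroxy-3-methoxybenzyl)butane-1,4-diyl dibenzoate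
Conditions: H2 (1 atm), 10% Pd/C, EtOAc/EtOH, rt
Reagents that add atoms: none
Why: Hydrogenolysis cleaves the two benzylic aryl ether C–O bonds, whereas the alkyl benzoates have no benzylic C–O bond and the stereocentres are not involved, so the target should result.

**Compound list**
1 | 4-(benzyloxy)-3-methoxybenzaldehyde (O-benzylvanillin) | COc1cc(C=O)ccc1OCc1ccccc1 | starting material
2 | 1-(benzyloxy)-2-methoxy-4-(2-methoxyethenyl)benzene (E/Z mixture) | COC=Cc1ccc(OCc2ccccc2)c(OC)c1 | intermediate
3 | 2-[4-(benzyloxy)-3-methoxyphenyl]acetaldehyde | COc1cc(CC=O)ccc1OCc1ccccc1 | intermediate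
4 | 3-(benzyloxy)-4-methoxybenzaldehyde (O-benzylisovanillin) | COc1ccc(C=O)cc1OCc1ccccc1 | starting material
5 | 2-(benzyloxy)-4-ethenyl-1-methoxybenzene | COc1ccc(C=C)cc1OCc1ccccc1 | intermediate
6 | B-{2-[3-(benzyloxy)-4-methoxyphenyl]ethyl}-9-borabicyclo[3.3.1]nonane | COc1ccc(CCB2C3CCCC2CCC3)cc1OCc1ccccc1 | intermediate (not isolated)
7 | 2-[3-(benzyloxy)-4-methoxyphenyl]ethanol | COc1ccc(CCO)cc1OCc1ccccc1 | intermediate
8 | 1-phenyl-1H-tetrazole-5-thiol | Sc1nnnn1-c1ccccc1 | starting material
9 | 5-({2-[3-(benzyloxy)-4-methoxyphenyl]ethyl}sulfanyl)-1-phenyl-1H-tetrazole | COc1ccc(CCSc2nnnn2-c2ccccc2)cc1OCc1ccccc1 | intermediate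
10 | 5-({2-[3-(benzyloxy)-4-methoxyphenyl]ethyl}sulfonyl)-1-phenyl-1H-tetrazole | COc1ccc(CCS(=O)(=O)c2nnnn2-c2ccccc2)cc1OCc1ccccc1 | intermediate
11 | (E)-1-[3-(benzyloxy)-4-methoxyphenyl]-4-[4-(benzyloxy)-3-methoxyphenyl]but-2-ene | COc1ccc(C/C=C/Cc2ccc(OCc3ccccc3)c(OC)c2)cc1OCc1ccccc1 | intermediate
12 | dimethyl (2R,3R)-2-[3-(benzyloxy)-4-methoxybenzyl]-3-[4-(benzyloxy)-3-methoxybenzyl]succinate | COc1ccc(C[C@@H](C(=O)OC)[C@H](C(=O)OC)Cc2ccc(OCc3ccccc3)c(OC)c2)cc1OCc1ccccc1 | intermediate
13 | (2R,3R)-2-[3-(benzyloxy)-4-methoxybenzyl]-3-[4-(benzyloxy)-3-methoxybenzyl]butane-1,4-diol | COc1ccc(C[C@@H](CO)[C@H](CO)Cc2ccc(OCc3ccccc3)c(OC)c2)cc1OCc1ccccc1 | intermediate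
14 | (2R,3R)-2-[3-(benzyloxy)-4-methoxybenzyl]-3-[4-(benzyloxy)-3-methoxybenzyl]butane-1,4-diyl dibenzoate | COc1ccc(C[C@@H](COC(=O)c2ccccc2)[C@H](COC(=O)c2ccccc2)Cc2ccc(OCc3ccccc3)c(OC)c2)cc1OCc1ccccc1 | intermediate
15 | (2R,3R)-2-(3-hydroxy-4-methoxybenzyl)-3-(4-hydroxy-3-methoxybenzyl)butane-1,4-diyl dibenzoate | COc1ccc(C[C@@H](COC(=O)c2ccccc2)[C@H](COC(=O)c2ccccc2)Cc2ccc(O)c(OC)c2)cc1O | target

**Step count**
Total: 11 steps. Longest linear sequence: 9 steps (4 → 15, steps 3 to 11).

**Steps most likely to fail**

1. Step 8 (Proposed new method). The chiral ligand may fail to discriminate the two faces of an alkene that has no directing group. Beta-hydride loss from the alkyl–palladium intermediate, alkene migration into conjugation with the arenes, or allylic C–H activation by divalent palladium with benzoquinone may also compete with the second carbonylation. Any Z-alkene carried over from step 7 would also be converted stereospecifically into the (R*,S*) diastereomer. The fallback uses only known chemistry, sets out from 4 (with 1 as the second building block) and rejoins the route at 13. Stobbe condensation of 4 with dimethyl succinate (NaOMe, MeOH, reflux) should give (E)-4-[3-(benzyloxy)-4-methoxyphenyl]-3-(methoxycarbonyl)but-3-enoic acid F1. Asymmetric hydrogenation of its carboxylate with a cationic rhodium bisphosphine catalyst such as [Rh(cod)(Et-DuPhos)]BF4, in the antipode that gives the R acid (H2, MeOH), should give (R)-4-[3-(benzyloxy)-4-methoxyphenyl]-3-(methoxycarbonyl)butanoic acid F2 with the benzyl ether intact. Reduction of the ester in the presence of the potassium carboxylate (KOH, then Ca(BH4)2, EtOH) should give (R)-4-[3-(benzyloxy)-4-methoxyphenyl]-3-(hydroxymethyl)butanoic acid F3, which on acidification closes to (R)-4-[3-(benzyloxy)-4-methoxybenzyl]dihydrofuran-2(3H)-one F4. In parallel, 1 is reduced (NaBH4, MeOH) to [4-(benzyloxy)-3-methoxyphenyl]methanol F5 and converted (PBr3, Et2O, 0 °C) into 1-(benzyloxy)-4-(bromomethyl)-2-methoxybenzene F6. Alkylation of the lithium enolate of F4 (LiN(SiMe3)2, THF, −78 °C) with F6 occurs anti to the C4 substituent and should give (3R,4R)-4-[3-(benzyloxy)-4-methoxybenzyl]-3-[4-(benzyloxy)-3-methoxybenzyl]dihydrofuran-2(3H)-one F7. LiAlH4 in THF then opens the lactone to diol 13, after which steps 10 and 11 follow unchanged.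

2. Step 7. Proton transfer from the acidic arylacetaldehyde to the sulfonyl carbanion may lead to aldol self-condensation, and E/Z selectivity may erode with an unbranched aldehyde. The fallback sets out from 3 and 4 and rejoins at 11. Non-basic Takai–Utimoto olefination of 3 with 2-(dichloromethyl)-4,4,5,5-tetramethyl-1,3,2-dioxaborolane (CrCl2, LiI, THF, rt) should give (E)-2-{3-[4-(benzyloxy)-3-methoxyphenyl]prop-1-en-1-yl}-4,4,5,5-tetramethyl-1,3,2-dioxaborolane F8. Aldehyde 4 is reduced (NaBH4, MeOH) to [3-(benzyloxy)-4-methoxyphenyl]methanol F9 and converted (PBr3, Et2O, 0 °C) into 2-(benzyloxy)-4-(bromomethyl)-1-methoxybenzene F10. Suzuki–Miyaura coupling of F8 with F10 (Pd(PPh3)4, K3PO4, THF/H2O, 60 °C) proceeds with retention of the alkene geometry and should give 11.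

3. Step 2. Acid-promoted aldol condensation or oligomerisation of the electron-rich arylacetaldehyde may occur during unmasking, or hydrolysis may be incomplete. The fallback sets out from 1 and rejoins at 3, avoiding acid altogether. Wittig methylenation of 1 (methyltriphenylphosphonium bromide, KOtBu, THF) should give 1-(benzyloxy)-4-ethenyl-2-methoxybenzene F11. Hydroboration with 9-BBN gives B-{2-[4-(benzyloxy)-3-methoxyphenyl]ethyl}-9-borabicyclo[3.3.1]nonane F12, and oxidation in the same flask (NaOH, H2O2) gives 2-[4-(benzyloxy)-3-methoxyphenyl]ethanol F13. Oxidation of F13 with Dess–Martin periodinane (NaHCO3, CH2Cl2, 0 °C → rt) under neutral conditions should give 3.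

**Further compounds**
F1 | step 8 | (E)-4-[3-(benzyloxy)-4-methoxyphenyl]-3-(methoxycarbonyl)but-3-enoic acid | COc1ccc(/C=C(\CC(=O)O)C(=O)OC)cc1OCc1ccccc1
F2 | step 8 | (R)-4-[3-(benzyloxy)-4-methoxyphenyl]-3-(methoxycarbonyl)butanoic acid | COc1ccc(C[C@@H](C(=O)OC)CC(=O)O)cc1OCc1ccccc1
F3 | step 8 | (R)-4-[3-(benzyloxy)-4-methoxyphenyl]-3-(hydroxymethyl)butanoic acid | COc1ccc(C[C@@H](CO)CC(=O)O)cc1OCc1ccccc1
F4 | step 8 | (R)-4-[3-(benzyloxy)-4-methoxybenzyl]dihydrofuran-2(3H)-one | COc1ccc(C[C@H]2COC(=O)C2)cc1OCc1ccccc1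
F5 | step 8 | [4-(benzyloxy)-3-methoxyphenyl]methanol | COc1cc(CO)ccc1OCc1ccccc1
F6 | step 8 | 1-(benzyloxy)-4-(bromomethyl)-2-methoxybenzene | COc1cc(CBr)ccc1OCc1ccccc1
F7 | step 8 | (3R,4R)-4-[3-(benzyloxy)-4-methoxybenzyl]-3-[4-(benzyloxy)-3-methoxybenzyl]dihydrofuran-2(3H)-one | COc1ccc(C[C@H]2COC(=O)[C@@H]2Cc2ccc(OCc3ccccc3)c(OC)c2)cc1OCc1ccccc1
F8 | step 7 | (E)-2-{3-[4-(benzyloxy)-3-methoxyphenyl]prop-1-en-1-yl}-4,4,5,5-tetramethyl-1,3,2-dioxaborolane | COc1cc(C/C=C/B2OC(C)(C)C(C)(C)O2)ccc1OCc1ccccc1
F9 | step 7 | [3-(benzyloxy)-4-methoxyphenyl]methanol | COc1ccc(CO)cc1OCc1ccccc1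
F10 | step 7 | 2-(benzyloxy)-4-(bromomethyl)-1-methoxybenzene | COc1ccc(CBr)cc1OCc1ccccc1
F11 | step 2 | 1-(benzyloxy)-4-ethenyl-2-methoxybenzene | COc1cc(C=C)ccc1OCc1ccccc1
F12 | step 2 | B-{2-[4-(benzyloxy)-3-methoxyphenyl]ethyl}-9-borabicyclo[3.3.1]nonane | COc1cc(CCB2C3CCCC2CCC3)ccc1OCc1ccccc1
F13 | step 2 | 2-[4-(benzyloxy)-3-methoxyphenyl]ethanol | COc1cc(CCO)ccc1OCc1ccccc1
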